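The data were computed on assumed constants; noise was put on by code.

- I started with an easy count: how much partner each flask holds beyond one per substrate.

all flasks: substrate 0.64 M

| run | partner | remark | time |
|---|---|---|---|
| alder | 1 M | run made earlier |  |
| grey | 0.768 M |  | 2.5 min |
| red | 1.92 M |  | 2.5 min |
| violet | 2.56 M |  | 2.5 min |

alder run (percent of the substrate charged)

| time / min | bis adduct / % | mono adduct / % |
|---|---|---|
| 0.200 | 3 | 49 |
| 0.667 | 2 | 73 |
| 1.33 | 0 | 80 |
| 2.00 | 2 | 81 |
| 2.50 | 0 | 86 |

(scatter of a reading: 2 percentage points)

- what is said of mono adduct includes crystals
- crystals is a solid; its amount is given per volume of the solution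
- candidate steps: substrate + partner -> mono adduct; partner + mono adduct -> bis adduct; partner + bis adduct -> tris adduct; crystals <-> mono adduct

1. which of these holds the largest part of the substrate at the end of grey (bis adduct / substrate / tris adduct / mono adduct)
2. which of these holds the largest part of the substrate at the end of red (bis adduct / substrate / tris adduct / mono adduct)
3. which of these holds the largest part of the substrate at the end of violet (bis adduct / substrate / tris adduct / mono adduct)
4. bis adduct at the end of grey, in percent of the substrate charged

- Alder's bis adduct read 2% at 2.00 min, about its scatter of 2 percentage points, so I dropped it from the count.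
- Past the first step, I took partner to fall twice as fast as tris adduct rises. Dividing one rate by the other removed time.
- Grey came to 0.100: surplus partner over twice c(substrate). I called this the surplus number; between zero and 1, it is the share of substrate ending as tris adduct once substrate and partner are both spent.
- Red came to 1.00 and violet to 1.50. Violet's number passed 1, too large for a share, so there it meant partner to spare after tris adduct had taken up the substrate.
- Grey's number stood below 0.5, so I called mono adduct for grey.
- Red's and violet's numbers stood above 0.5, so they pointed to tris adduct at the far end, but gave no call for 2.5 min.
- Alder tested it. Its number was 0.281, yet its last readings left 14.0% outside mono and bis adduct, which is less. One number had no clock, so I left red and violet open.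
- The forecast went further: mono adduct, mono adduct and mono adduct for grey, red and violet, with bis adduct in grey at 1.2% (0.3% to 3%). Its ground was “the crystals should keep mono the largest”.
- The flasks gave mono adduct, mono adduct and tris adduct. Grey's bis adduct was 0.760%.

    substrate + partner → mono adduct (k = 0.0835 M⁻¹ s⁻¹)
    partner + mono adduct → bis adduct (k = 0.0375 M⁻¹ s⁻¹)
    partner + bis adduct → tris adduct (k = 0.277 M⁻¹ s⁻¹)
    crystals ⇌ mono adduct, rate k4*(cs4 - [mono adduct]) while solid is left; crystals form when [mono adduct] > cs4 (solubility = 33.0 mM, k = 0.263 s⁻¹)

- Grey ended with tris adduct at 8.82% against its number of 0.100, with substrate at 9.0% and partner at 8.8%. Violet, at 1.50, ended with tris adduct at 55.2% and mono adduct at 44.2%. A neighbour flask like grey but with 2.6 M of substrate has a surplus number of −0.352, below zero, which makes partner the limiting reagent. That neighbour ended with partner at 0%, tris adduct at 0.379% and substrate at 72%.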